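**Plan**

1. Atoms carry the numbers of the heavy atoms in the order of the target SMILES. The catechol ring (C35, C36, C37, C39, C41, C42) hangs on the cage by only two bonds, C35–C16 and C42–C43, and shares only the C35–C42 edge with the carbocycle C14–C15–C16–C35–C42–C43.
2. The retrosynthesis therefore trades the two phenolic C–O bonds for C–B bonds and cuts C35–C42, C36–C37 and C39–C41, leaving ethynyl groups on C16 and C43 and a diborylacetylene (C37, C39).
3. The diyne is unravelled at C16–O17 and C16–C35 (enolate hydroxylation, Sonogashira), C21–C22 (Heck), O13–C14 (dearomatising spiroetherification), C23–aryl, C12–C23, C10–C11 and C42–C43, back to 4-hydroxybenzaldehyde.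
4. Forward, the chain C43–C11–C12 is built linearly; the rings then arise in the order tetrahydrofuran (O13–C14), dihydropyran of the 8-oxabicyclo[3.2.1]octene (C21–C22), and last the carbocycle plus the arene in one [2+2+2] event.
5. Stereochemistry: C43 from a Rh/DTBM-SEGPHOS conjugate alkynylation, C11 by 1,2-induction in an enolate benzylation, C12 by Ru–TsDPEN transfer hydrogenation, C14 by the tether in the Heck desymmetrisation, C16 by enolate hydroxylation on the face away from the C43 alkynyl group.
6. Oxidation of both C–B bonds and removal of two MOM ethers finish the synthesis.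

Key step: step 24

Remark: 10, 12, 17 and 33 are taken as purchased; the sense of induction in step 8 is assigned by analogy with other β-aryl enals, and the ligand antipode that delivers (3S)-13 is the one meant.

Abbreviations: Ar1CH2 = 2-methoxy-4-(methoxymethoxy)benzyl; Ar2 = 2,4-dimethoxy-3-(methoxymethoxy)phenyl; TIPS = triisopropylsilyl; TMS = trimethylsilyl; MOM = methoxymethyl; Bpin = 4,4,5,5-tetramethyl-1,3,2-dioxaborolan-2-yl.

**Route**

Step 1
Reactants: 1 4-hydroxy-2-methoxybenzaldehyde
Product: 2 2-methoxy-4-(methoxymethoxy)benzaldehyde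
Conditions: MOMCl, i-Pr2NEt, CH2Cl2, 0 °C → rt
Reagents that add atoms: chloromethyl methyl ether, COCCl
Why: Base-mediated O-alkylation (Williamson-type etherification) of the acidic phenol para to the formyl group should install an acetal ether that withstands the enolate, organometallic, palladium and fluoride steps ahead and falls off with acid at the very end.

Step 2
Reactants: 2 2-methoxy-4-(methoxymethoxy)benzaldehyde
Product: 3 [2-methoxy-4-(methoxymethoxy)phenyl]methanol
Conditions: NaBH4, MeOH, 0 °C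
Reagents that add atoms: none
Why: Borohydride reduction of the aryl aldehyde should give the benzylic alcohol cleanly, the MOM acetal being inert to hydride.

Step 3
Reactants: 3 [2-methoxy-4-(methoxymethoxy)phenyl]methanol
Product: 4 1-(bromomethyl)-2-methoxy-4-(methoxymethoxy)benzene
Conditions: CBr4, PPh3, CH2Cl2, 0 °C; used without storage
Reagents that add atoms: tetrabromomethane, BrC(Br)(Br)Br
Why: The Appel reaction converts the benzylic alcohol into the bromide under neutral conditions, so the acid-labile MOM ether survives, and the electron-rich, labile bromide is taken on at once.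

Step 4
Reactants: 5 2,6-dimethoxyphenol
Product: 6 1,3-dimethoxy-2-(methoxymethoxy)benzene
Conditions: NaH, MOMCl, DMF, 0 °C → rt
Reagents that add atoms: chloromethyl methyl ether, COCCl
Why: O-Alkylation of the hindered sodium phenoxide with MOMCl (Williamson-type etherification) protects the future C30 phenol as the same acetal used on the other ring.

Step 5
Reactants: 6 1,3-dimethoxy-2-(methoxymethoxy)benzene
Product: 7 1-bromo-2,4-dimethoxy-3-(methoxymethoxy)benzene
Conditions: NBS, MeCN, 0 °C → rt
Reagents that add atoms: N-bromosuccinimide, O=C1CCC(=O)N1Br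
Why: Electrophilic aromatic bromination should occur para to one outer methoxy group and ortho to the other, as in 1,2,3-trialkoxybenzenes whose twisted central alkoxy group donates least, giving the substitution pattern needed at C24.

Step 6
Reactants: 8 4-hydroxybenzaldehyde
Product: 9 4-[(triisopropylsilyl)oxy]benzaldehyde
Conditions: TIPSCl, imidazole, DMF, rt
Reagents that add atoms: chlorotriisopropylsilane, CC(C)[Si](Cl)(C(C)C)C(C)C
Why: Silylation of the phenol gives a bulky aryl silyl ether that survives methanolic carbonate and organometallics yet is cleaved by fluoride faster than an alkynylsilane.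

Step 7
Reactants: 9 4-[(triisopropylsilyl)oxy]benzaldehyde; 10 (triphenylphosphoranylidene)acetaldehyde
Product: 11 (E)-3-{4-[(triisopropylsilyl)oxy]phenyl}prop-2-enal
Conditions: toluene, 90 °C
Reagents that add atoms: none
Why: Wittig olefination with the stabilised formyl ylide should give the (E)-enal, the C11 and C12 carbons arriving with the ylide.

Step 8
Reactants: 11 (E)-3-{4-[(triisopropylsilyl)oxy]phenyl}prop-2-enal; 12 ethynyltriisopropylsilane
Product: 13 (3S)-3-{4-[(triisopropylsilyl)oxy]phenyl}-5-(triisopropylsilyl)pent-4-ynal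
Conditions: [Rh(OAc)(C2H4)2]2 (2.5 mol%), (S)-DTBM-SEGPHOS (6 mol%), MeOH, 40 °C
Reagents that add atoms: none
Why: In this rhodium-catalysed asymmetric conjugate alkynylation of a β-aryl enal the alkynylrhodium bound to the chiral bisphosphine adds to one enal face and thereby sets C43 (3S), while the bulky silyl group keeps the alkyne from dimerising and later shields it through the palladium steps.

Step 9
Reactants: 13 (3S)-β-alkynyl aldehyde
Product: 14 (3S)-3-{4-[(triisopropylsilyl)oxy]phenyl}-5-(triisopropylsilyl)pent-4-ynoic acid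
Conditions: NaClO2, NaH2PO4, 2-methyl-2-butene, t-BuOH/H2O, 0 °C → rt
Reagents that add atoms: sodium chlorite, [Na+].[O-]Cl=O
Why: Pinnick oxidation takes the aldehyde to the acid under buffered conditions with 2-methyl-2-butene scavenging hypochlorite, so neither the benzylic–propargylic stereocentre nor the silyl groups are disturbed.

Step 10
Reactants: 14 (3S)-β-alkynyl acid
Product: 15 (3S)-N-methoxy-N-methyl-3-{4-[(triisopropylsilyl)oxy]phenyl}-5-(triisopropylsilyl)pent-4-ynamide
Conditions: MeNHOMe·HCl, EDC·HCl, Et3N, DMAP (cat.), CH2Cl2, 0 °C → rt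
Reagents that add atoms: N,O-dimethylhydroxylamine hydrochloride, CNOC.Cl
Why: Carbodiimide-mediated amide coupling gives the Weinreb amide, which alkylates cleanly as its enolate and later stops organolithium addition at the ketone stage.

Step 11
Reactants: 15 (3S)-Weinreb amide; 4 1-(bromomethyl)-2-methoxy-4-(methoxymethoxy)benzene
Product: 16 (2S,3S)-N-methoxy-2-[2-methoxy-4-(methoxymethoxy)benzyl]-N-methyl-3-{4-[(triisopropylsilyl)oxy]phenyl}-5-(triisopropylsilyl)pent-4-ynamide
Conditions: LiN(i-Pr)2, THF, −78 °C; then 4, −78 → −40 °C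
Reagents that add atoms: none
Why: In this enolate alkylation the allylic-strain-minimised conformer has the C43–H bond eclipsing the enolate, so the benzylic bromide comes in anti to the aryl group past the slim alkynyl group, which should set C11 with the benzyl group syn to the alkyne (2S).

Step 12
Reactants: 16 (2S,3S)-benzylated Weinreb amide; 17 ethynyltrimethylsilane
Product: 19 (4S,5S)-4-[2-methoxy-4-(methoxymethoxy)benzyl]-5-{4-[(triisopropylsilyl)oxy]phenyl}-7-(triisopropylsilyl)-1-(trimethylsilyl)hepta-1,6-diyn-3-one, via lithium (trimethylsilyl)acetylide 18 (not isolated)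
Conditions: 17, n-BuLi, THF, −78 °C; then 16, −78 → −20 °C; cold aq NH4Cl
Reagents that add atoms: none
Why: In the Weinreb ketone synthesis the lithium acetylide adds once to give a chelated tetrahedral adduct that collapses to the ynone only on cold aqueous quench, which avoids over-addition and base-mediated epimerisation at C11.

Step 13
Reactants: 19 (4S,5S)-ynone
Product: 20 (3S,4S,5S)-4-[2-methoxy-4-(methoxymethoxy)benzyl]-5-{4-[(triisopropylsilyl)oxy]phenyl}-7-(triisopropylsilyl)-1-(trimethylsilyl)hepta-1,6-diyn-3-ol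
Conditions: Ru[(S,S)-TsDPEN](p-cymene) (5 mol%), i-PrOH, rt
Reagents that add atoms: none
Why: In the Noyori asymmetric transfer hydrogenation of an alkynyl ketone the (S,S) catalyst, which treats the alkyne as the π-substituent, delivers hydride to the face that gives the 3S carbinol at C12, in line with the Felkin–Anh preference of the substrate, and the base-free conditions leave C11 untouched.

Step 14
Reactants: 20 (3S,4S,5S)-TMS-propargylic alcohol
Product: 21 (3S,4S,5S)-4-[2-methoxy-4-(methoxymethoxy)benzyl]-5-{4-[(triisopropylsilyl)oxy]phenyl}-7-(triisopropylsilyl)hepta-1,6-diyn-3-ol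
Conditions: K2CO3 (0.3 equiv), MeOH, 0 °C, short contact
Reagents that add atoms: none
Why: Methoxide-mediated protiodesilylation removes the trimethylsilyl group from the alkyne within minutes, whereas the triisopropylsilyl groups on the other alkyne and on the phenol are too hindered to react at 0 °C.

Step 15
Reactants: 21 (3S,4S,5S)-terminal propargylic alcohol; 7 1-bromo-2,4-dimethoxy-3-(methoxymethoxy)benzene
Product: 24 (1Z,3S,4S,5S)-2-[2,4-dimethoxy-3-(methoxymethoxy)phenyl]-1-iodo-4-[2-methoxy-4-(methoxymethoxy)benzyl]-5-{4-[(triisopropylsilyl)oxy]phenyl}-7-(triisopropylsilyl)hept-1-en-6-yn-3-ol, via arylmagnesium bromide 22 (not isolated), via cyclic alkenylmagnesium alkoxide 23 (not isolated)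
Conditions: 7, Mg, THF; then 21, CuI (20 mol%), THF, 0 → 40 °C; then I2, −40 → 0 °C
Reagents that add atoms: iodine, II
Why: In this copper-catalysed anti-carbomagnesiation of a propargylic alkoxide the aryl group is delivered to the proximal alkyne carbon C23 and magnesium to C22 within a five-membered oxamagnesacycle, so iodinolysis with retention should give the vinyl iodide with iodine cis to C12, the geometry the later ring closure requires.

Step 16
Reactants: 24 (1Z,3S,4S,5S)-vinyl iodide
Product: 25 (1Z,3S,4S,5S)-2-[2,4-dimethoxy-3-(methoxymethoxy)phenyl]-5-(4-hydroxyphenyl)-1-iodo-4-[2-methoxy-4-(methoxymethoxy)benzyl]-7-(triisopropylsilyl)hept-1-en-6-yn-3-ol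
Conditions: Bu4NF, AcOH, THF, 0 °C
Reagents that add atoms: none
Why: Fluoride cleaves the aryl silyl ether (phenoxide leaving group) far faster than the hindered alkynyl C–Si bond, so buffered fluoride at 0 °C should free only the phenol.

Step 17
Reactants: 25 phenol–allylic alcohol
Product: 26 (2S,3S,4R)-2-{(Z)-1-[2,4-dimethoxy-3-(methoxymethoxy)phenyl]-2-iodoethenyl}-3-[2-methoxy-4-(methoxymethoxy)benzyl]-4-[(triisopropylsilyl)ethynyl]-1-oxaspiro[4.5]deca-6,9-dien-8-one
Conditions: PhI(OAc)2, MeCN, 0 °C
Reagents that add atoms: none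
Why: In this oxidative dearomatisation (para-spiroetherification) the C12 hydroxyl traps the activated phenol at C14 in a 5-exo mode to close the tetrahydrofuran, and because the dienone is still symmetrical no stereocentre is formed at C14 yet.

Step 18
Reactants: 26 spirodienone vinyl iodide
Product: 27 oxa-bridged tricyclic trienone: 8-oxabicyclo[3.2.1]octene core (O13 between C12 and C14, C11–C43 bridge, C21–C22=C23 bridge) fused along C14–C21 to the cyclohexadienone C14–C15=C16–C18(=O)–C20=C21, with Ar2 on C23, Ar1CH2 on C11 and TIPS-ethynyl on C43 (11S,12S,14R,43R)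
Conditions: Pd(OAc)2 (15 mol%), P(o-tol)3 (30 mol%), KOAc, DMF, 80 °C
Reagents that add atoms: none
Why: In this intramolecular Heck reaction (6-exo-trig) the alkenylpalladium at C22 can reach only the dienone double bond on the face of the tetrahydrofuran that carries the C12 substituent, which fixes C14, and the palladium enolate is expected to equilibrate through its oxygen-bound form before β-hydride elimination restores the C20=C21 enone, the bulky silyl group keeping the nearby alkyne out of a competing 6-exo-dig insertion.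

Step 19
Reactants: 27 tricyclic trienone
Product: 28 16-iodo derivative of 27 (iodine on C16 of the C15=C16 enone)
Conditions: I2, pyridine/CH2Cl2, rt
Reagents that add atoms: iodine, II
Why: α-Iodination of an enone by pyridine-mediated conjugate addition, iodination and elimination should take place only at C16 of the β-unsubstituted C15=C16 enone, because C21 of the other enone is fully substituted and cannot accept the nucleophile.

Step 20
Reactants: 28 α-iodoenone; 17 ethynyltrimethylsilane
Product: 29 16-[(trimethylsilyl)ethynyl] derivative of 27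
Conditions: PdCl2(PPh3)2 (5 mol%), CuI (10 mol%), i-Pr2NH, THF, 0 °C → rt
Reagents that add atoms: none
Why: Sonogashira coupling of the α-iodoenone installs the C16–C35 bond while C16 is still trigonal, so that the oxygen can be added afterwards from the open face.

Step 21
Reactants: 29 2-alkynyl enone
Product: 30 15,16-dihydro derivative of 29 (C15H2, C16H bearing the TMS-ethynyl group; mixture of C16 epimers)
Conditions: [(Ph3P)CuH]6, toluene, H2O (2 equiv), rt
Reagents that add atoms: none
Why: Conjugate reduction with the phosphine-stabilised copper hydride delivers hydride to C15, the only unsubstituted β-carbon, the β- and δ-carbons C21 and C23 of the dienone being fully substituted, and the configuration at C16 of the ketone formed is immaterial.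

Step 22
Reactants: 30 α-alkynyl ketone
Product: 31 16-hydroxy derivative of 30: tertiary α-ketol with OH cis to O13 and TMS-ethynyl cis to C43 (16S)
Conditions: KN(SiMe3)2, THF, −78 °C; then 2-(phenylsulfonyl)-3-phenyloxaziridine, −78 °C
Reagents that add atoms: 2-(phenylsulfonyl)-3-phenyloxaziridine, O=S(=O)(c1ccccc1)N1OC1c1ccccc1
Why: In this enolate hydroxylation with an N-sulfonyloxaziridine (Davis oxidation) C16 is the only enolisable position, and because the silylethynyl group on C43 lies under the ring while the O13 face is open, oxygen should be delivered cis to O13, which leaves the C16 alkynyl group cis to C43 as the cyclisation needs.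

Step 23
Reactants: 31 bis-silylated diyne
Product: 32 diyne: 31 with both silyl groups removed, ethynyl on C16 and on C43 (11S,12S,14R,16S,43R)
Conditions: Bu4NF, AcOH, THF, 0 °C → rt
Reagents that add atoms: none
Why: Fluoride-mediated desilylation cleaves both alkynyl C–Si bonds, the acetic acid buffer protecting the tertiary α-ketol from base-induced retro-addition or rearrangement.

Step 24
Reactants: 32 diethynyl oxatricyclic dienone; 33 1,2-bis(4,4,5,5-tetramethyl-1,3,2-dioxaborolan-2-yl)ethyne
Product: 34 diboronate: full target skeleton with Bpin on C37 and C39 and both spectator phenols as MOM ethers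
Conditions: Cp*RuCl(cod) (10 mol%), 33 (4 equiv), ClCH2CH2Cl, 40 °C, 32 added slowly by syringe pump
Reagents that add atoms: none
Why: The two terminal alkynes couple oxidatively on the Cp*RuCl fragment to a ruthenacyclopentadiene that already holds the C35–C42 bond and the carbocycle C14–C15–C16–C35–C42–C43; insertion of 33 then forms C36–C37 and reductive elimination forms C39–C41, releasing the arene. The closest known reaction type is the ruthenium- or cobalt-catalysed [2+2+2] cyclotrimerisation of α,ω-diynes with alkynylboronates. The six-membered carbocycle closes by metal-templated coupling of a 1,7-diyne whose ethynyl groups are cis and 1,3-diaxial across C14–C15–C16 (C43 pseudoaxial on C14 with its ethynyl group endo under the ring, the C16 ethynyl axial, the hydroxyl equatorial), and the benzene ring closes by the insertion and reductive elimination pair. No stereocentre is created, since C16 and C43 are set in steps 22 and 8, and only the 16S epimer can bring the alkynes together. The step needs cross-selectivity over self-oligomerisation of the diyne and over binding of the dienone, which slow addition of 32 to an excess of the hindered 33 (which does not trimerise by itself) and the fully substituted alkenes of the substrate should secure, and regiochemistry is moot because 33 is symmetrical. The gain in aromaticity offsets the strain of the new bridged ring, and boron serves as a stable stand-in for oxygen on the two-carbon unit.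

Step 25
Reactants: 34 diboronate
Product: 35 bis-MOM ether of the target (free catechol at C37 and C39, free C16–OH)
Conditions: NaBO3·4H2O, THF/H2O, rt
Reagents that add atoms: sodium perborate (NaBO3·4H2O, shown as its dimeric anion without water), [Na+].[Na+].O[B-]1(O)OO[B-](O)(O)OO1
Why: Oxidation of the aryl boronates with perborate (peroxide addition to boron followed by 1,2-aryl shift from boron to oxygen) converts both C–B bonds into C–O bonds at the same carbons and is mild enough to spare the hindered dienone.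

Step 26
Reactants: 35 bis-MOM ether
Product: 36 CNP0246028.1 (11S,12S,14R,16S,43R in the SMILES numbering)
Conditions: HCl (3 M aq), MeOH, 40 °C
Reagents that add atoms: none
Why: Acid-catalysed acetal cleavage removes both MOM groups, while the bridged ether and the bridgehead tertiary alcohol cannot ionise and the methyl ethers are inert.

**Compound list**

1 | 4-hydroxy-2-methoxybenzaldehyde | COc1cc(O)ccc1C=O | starting material
2 | 2-methoxy-4-(methoxymethoxy)benzaldehyde | COCOc1ccc(C=O)c(OC)c1 | intermediate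
3 | [2-methoxy-4-(methoxymethoxy)phenyl]methanol | COCOc1ccc(CO)c(OC)c1 | intermediate
4 | 1-(bromomethyl)-2-methoxy-4-(methoxymethoxy)benzene | COCOc1ccc(CBr)c(OC)c1 | intermediate
5 | 2,6-dimethoxyphenol | COc1cccc(OC)c1O | starting material
6 | 1,3-dimethoxy-2-(methoxymethoxy)benzene | COCOc1c(OC)cccc1OC | intermediate
7 | 1-bromo-2,4-dimethoxy-3-(methoxymethoxy)benzene | COCOc1c(OC)ccc(Br)c1OC | intermediate
8 | 4-hydroxybenzaldehyde | O=Cc1ccc(O)cc1 | starting material
9 | 4-[(triisopropylsilyl)oxy]benzaldehyde | O=Cc1ccc(O[Si](C(C)C)(C(C)C)C(C)C)cc1 | intermediate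
10 | (triphenylphosphoranylidene)acetaldehyde | O=CC=P(c1ccccc1)(c1ccccc1)c1ccccc1 | starting material
11 | (E)-3-{4-[(triisopropylsilyl)oxy]phenyl}prop-2-enal | O=C/C=C/c1ccc(O[Si](C(C)C)(C(C)C)C(C)C)cc1 | intermediate
12 | ethynyltriisopropylsilane | C#C[Si](C(C)C)(C(C)C)C(C)C | starting material
13 | (3S)-3-{4-[(triisopropylsilyl)oxy]phenyl}-5-(triisopropylsilyl)pent-4-ynal | O=CC[C@H](C#C[Si](C(C)C)(C(C)C)C(C)C)c1ccc(O[Si](C(C)C)(C(C)C)C(C)C)cc1 | intermediate
14 | (3S)-3-{4-[(triisopropylsilyl)oxy]phenyl}-5-(triisopropylsilyl)pent-4-ynoic acid | OC(=O)C[C@H](C#C[Si](C(C)C)(C(C)C)C(C)C)c1ccc(O[Si](C(C)C)(C(C)C)C(C)C)cc1 | intermediate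
15 | (3S)-N-methoxy-N-methyl-3-{4-[(triisopropylsilyl)oxy]phenyl}-5-(triisopropylsilyl)pent-4-ynamide | CON(C)C(=O)C[C@H](C#C[Si](C(C)C)(C(C)C)C(C)C)c1ccc(O[Si](C(C)C)(C(C)C)C(C)C)cc1 | intermediate
16 | (2S,3S)-N-methoxy-2-[2-methoxy-4-(methoxymethoxy)benzyl]-N-methyl-3-{4-[(triisopropylsilyl)oxy]phenyl}-5-(triisopropylsilyl)pent-4-ynamide | CON(C)C(=O)[C@@H](Cc1ccc(OCOC)cc1OC)[C@H](C#C[Si](C(C)C)(C(C)C)C(C)C)c1ccc(O[Si](C(C)C)(C(C)C)C(C)C)cc1 | intermediate
17 | ethynyltrimethylsilane | C#C[Si](C)(C)C | starting material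
18 | lithium (trimethylsilyl)acetylide | [Li]C#C[Si](C)(C)C | intermediate
19 | (4S,5S)-4-[2-methoxy-4-(methoxymethoxy)benzyl]-5-{4-[(triisopropylsilyl)oxy]phenyl}-7-(triisopropylsilyl)-1-(trimethylsilyl)hepta-1,6-diyn-3-one | C[Si](C)(C)C#CC(=O)[C@@H](Cc1ccc(OCOC)cc1OC)[C@H](C#C[Si](C(C)C)(C(C)C)C(C)C)c1ccc(O[Si](C(C)C)(C(C)C)C(C)C)cc1 | intermediate
20 | (3S,4S,5S)-4-[2-methoxy-4-(methoxymethoxy)benzyl]-5-{4-[(triisopropylsilyl)oxy]phenyl}-7-(triisopropylsilyl)-1-(trimethylsilyl)hepta-1,6-diyn-3-ol | C[Si](C)(C)C#C[C@@H](O)[C@@H](Cc1ccc(OCOC)cc1OC)[C@H](C#C[Si](C(C)C)(C(C)C)C(C)C)c1ccc(O[Si](C(C)C)(C(C)C)C(C)C)cc1 | intermediate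
21 | (3S,4S,5S)-4-[2-methoxy-4-(methoxymethoxy)benzyl]-5-{4-[(triisopropylsilyl)oxy]phenyl}-7-(triisopropylsilyl)hepta-1,6-diyn-3-ol | C#C[C@@H](O)[C@@H](Cc1ccc(OCOC)cc1OC)[C@H](C#C[Si](C(C)C)(C(C)C)C(C)C)c1ccc(O[Si](C(C)C)(C(C)C)C(C)C)cc1 | intermediate
22 | [2,4-dimethoxy-3-(methoxymethoxy)phenyl]magnesium bromide | COCOc1c(OC)ccc([Mg]Br)c1OC | intermediate
23 | cyclic (Z)-alkenylmagnesium alkoxide from 21 (2,5-dihydro-1,2-oxamagnesole, Ar2 on C23, Mg on C22) | [Mg]1O[C@@H]([C@@H](Cc2ccc(OCOC)cc2OC)[C@H](C#C[Si](C(C)C)(C(C)C)C(C)C)c2ccc(O[Si](C(C)C)(C(C)C)C(C)C)cc2)C(c2ccc(OC)c(OCOC)c2OC)=C1 | intermediate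
24 | (1Z,3S,4S,5S)-2-[2,4-dimethoxy-3-(methoxymethoxy)phenyl]-1-iodo-4-[2-methoxy-4-(methoxymethoxy)benzyl]-5-{4-[(triisopropylsilyl)oxy]phenyl}-7-(triisopropylsilyl)hept-1-en-6-yn-3-ol | I/C=C(\[C@@H](O)[C@@H](Cc1ccc(OCOC)cc1OC)[C@H](C#C[Si](C(C)C)(C(C)C)C(C)C)c1ccc(O[Si](C(C)C)(C(C)C)C(C)C)cc1)c1ccc(OC)c(OCOC)c1OC | intermediate
25 | (1Z,3S,4S,5S)-2-[2,4-dimethoxy-3-(methoxymethoxy)phenyl]-5-(4-hydroxyphenyl)-1-iodo-4-[2-methoxy-4-(methoxymethoxy)benzyl]-7-(triisopropylsilyl)hept-1-en-6-yn-3-ol | I/C=C(\[C@@H](O)[C@@H](Cc1ccc(OCOC)cc1OC)[C@H](C#C[Si](C(C)C)(C(C)C)C(C)C)c1ccc(O)cc1)c1ccc(OC)c(OCOC)c1OC | intermediate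
26 | (2S,3S,4R)-2-{(Z)-1-[2,4-dimethoxy-3-(methoxymethoxy)phenyl]-2-iodoethenyl}-3-[2-methoxy-4-(methoxymethoxy)benzyl]-4-[(triisopropylsilyl)ethynyl]-1-oxaspiro[4.5]deca-6,9-dien-8-one | I/C=C(\[C@H]1OC2(C=CC(=O)C=C2)[C@@H](C#C[Si](C(C)C)(C(C)C)C(C)C)[C@@H]1Cc1ccc(OCOC)cc1OC)c1ccc(OC)c(OCOC)c1OC | intermediate
27 | oxa-bridged tricyclic trienone (C15=C16 enone, TIPS-ethynyl on C43, Ar1CH2 on C11, Ar2 on C23; 11S,12S,14R,43R) | COc1cc(OCOC)ccc1C[C@@H]1[C@@H]2O[C@@]3([C@H]1C#C[Si](C(C)C)(C(C)C)C(C)C)C=CC(=O)C=C3C=C2c1ccc(OC)c(OCOC)c1OC | intermediate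
28 | 16-iodo derivative of 27 | COc1cc(OCOC)ccc1C[C@@H]1[C@@H]2O[C@@]3([C@H]1C#C[Si](C(C)C)(C(C)C)C(C)C)C=C(I)C(=O)C=C3C=C2c1ccc(OC)c(OCOC)c1OC | intermediate
29 | 16-[(trimethylsilyl)ethynyl] derivative of 27 | COc1cc(OCOC)ccc1C[C@@H]1[C@@H]2O[C@@]3([C@H]1C#C[Si](C(C)C)(C(C)C)C(C)C)C=C(C#C[Si](C)(C)C)C(=O)C=C3C=C2c1ccc(OC)c(OCOC)c1OC | intermediate
30 | 15,16-dihydro derivative of 29 (C16 epimers) | COc1cc(OCOC)ccc1C[C@@H]1[C@@H]2O[C@@]3([C@H]1C#C[Si](C(C)C)(C(C)C)C(C)C)CC(C#C[Si](C)(C)C)C(=O)C=C3C=C2c1ccc(OC)c(OCOC)c1OC | intermediate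
31 | 16-hydroxy derivative of 30 (16S; OH cis to O13) | COc1cc(OCOC)ccc1C[C@@H]1[C@@H]2O[C@@]3([C@H]1C#C[Si](C(C)C)(C(C)C)C(C)C)C[C@](O)(C#C[Si](C)(C)C)C(=O)C=C3C=C2c1ccc(OC)c(OCOC)c1OC | intermediate
32 | diethynyl oxatricyclic dienone (ethynyl on C16 and C43; 11S,12S,14R,16S,43R) | COc1cc(OCOC)ccc1C[C@@H]1[C@@H]2O[C@@]3([C@H]1C#C)C[C@](O)(C#C)C(=O)C=C3C=C2c1ccc(OC)c(OCOC)c1OC | intermediate
33 | 1,2-bis(4,4,5,5-tetramethyl-1,3,2-dioxaborolan-2-yl)ethyne | CC1(C)OB(C#CB2OC(C)(C)C(C)(C)O2)OC1(C)C | starting material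
34 | C37,C39-diboronate of the bis-MOM target skeleton | COc1cc(OCOC)ccc1C[C@@H]1[C@@H]2O[C@@]34C[C@@](O)(C(=O)C=C3C=C2c2ccc(OC)c(OCOC)c2OC)c2cc(B5OC(C)(C)C(C)(C)O5)c(B5OC(C)(C)C(C)(C)O5)cc2[C@@H]14 | intermediate
35 | bis-MOM ether of the target | COc1cc(OCOC)ccc1C[C@@H]1[C@@H]2O[C@@]34C[C@@](O)(C(=O)C=C3C=C2c2ccc(OC)c(OCOC)c2OC)c2cc(O)c(O)cc2[C@@H]14 | intermediate
36 | CNP0246028.1 | COc1cc(O)ccc1C[C@@H]1[C@@H]2O[C@@]34C[C@@](O)(C(=O)C=C3C=C2c2ccc(OC)c(O)c2OC)c2cc(O)c(O)cc2[C@@H]14 | target

**Count and risks**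

Total steps: 26. Longest linear sequence: 21 steps (steps 6 to 26, from 4-hydroxybenzaldehyde 8).

Step 24. The diyne may oligomerise with itself, or the bulky diborylalkyne may fail to insert into the ruthenacycle. Fallback: setting out from 32, the cyclotrimerisation is run with the unhindered 2-ethynyl-4,4,5,5-tetramethyl-1,3,2-dioxaborolane under the same catalyst. The same three C–C bonds and both rings form, and the product should be the C37 monoboronate F1 mixed with the C39 monoboronate F2. NaBO3·4H2O then gives the C37 phenol F3 and the C39 phenol F4. The second oxygen is put in by C–H oxidation: IBX in DMF should oxidise each phenol at its less hindered ortho carbon (C39 and C37 respectively) to the same ortho-quinone F5, which Na2S2O4 reduces to the catechol 35, where the route is rejoined.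

Step 18. After insertion the palladium sits on C20 with no syn hydrogen on C21, so protonation or reduction of the palladium enolate may outrun β-hydride elimination; insertion into the neighbouring alkyne is a second escape. Fallback: from 26, a deliberately reductive Heck cyclisation (Pd(OAc)2, PPh3, HCO2Na, DMF, 80 °C) should give the cis-fused C20,C21-dihydro ketone F6. Silylation (Me3SiOTf, Et3N) can enolise only toward C20 and gives the trimethylsilyl dienol ether F7, and Saegusa–Ito dehydrogenation with Pd(OAc)2 in MeCN returns to 27.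

Step 15. Carbomagnesiation of the hindered secondary propargylic alkoxide may be sluggish, with deprotonation of the terminal alkyne and erosion of regio- or geometric control as competing processes. Fallback: from 20, which still carries the alkynyl trimethylsilyl group, a rhodium-catalysed syn-hydroarylation ([Rh(OH)(cod)]2, dioxane/H2O, 60 °C) is run with [2,4-dimethoxy-3-(methoxymethoxy)phenyl]boronic acid F8, made from 7 by n-BuLi, B(OMe)3 and mild aqueous work-up. It should place the aryl group on C23, remote from silicon, and hydrogen on C22, giving the (1Z,3S,4S,5S)-vinylsilane F9 with silicon cis to C12. Iododesilylation with N-iodosuccinimide (MeCN/ClCH2CN, 0 °C) proceeds with retention and delivers 24.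

**Further compounds**

F1 | step 24 | C37 monoboronate of the bis-MOM target skeleton | COc1cc(OCOC)ccc1C[C@@H]1[C@@H]2O[C@@]34C[C@@](O)(C(=O)C=C3C=C2c2ccc(OC)c(OCOC)c2OC)c2cc(B5OC(C)(C)C(C)(C)O5)ccc2[C@@H]14
F2 | step 24 | C39 monoboronate of the bis-MOM target skeleton | COc1cc(OCOC)ccc1C[C@@H]1[C@@H]2O[C@@]34C[C@@](O)(C(=O)C=C3C=C2c2ccc(OC)c(OCOC)c2OC)c2ccc(B5OC(C)(C)C(C)(C)O5)cc2[C@@H]14
F3 | step 24 | C37 phenol (39-deoxy-35) | COc1cc(OCOC)ccc1C[C@@H]1[C@@H]2O[C@@]34C[C@@](O)(C(=O)C=C3C=C2c2ccc(OC)c(OCOC)c2OC)c2cc(O)ccc2[C@@H]14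
F4 | step 24 | C39 phenol (37-deoxy-35) | COc1cc(OCOC)ccc1C[C@@H]1[C@@H]2O[C@@]34C[C@@](O)(C(=O)C=C3C=C2c2ccc(OC)c(OCOC)c2OC)c2ccc(O)cc2[C@@H]14
F5 | step 24 | C37,C39 ortho-quinone corresponding to 35 | COc1cc(OCOC)ccc1C[C@@H]1[C@@H]2O[C@@]34C[C@@](O)(C(=O)C=C3C=C2c2ccc(OC)c(OCOC)c2OC)C2=CC(=O)C(=O)C=C2[C@@H]14
F6 | step 18 | C20,C21-dihydro-27 (H on C21 cis to C43) | COc1cc(OCOC)ccc1C[C@@H]1[C@@H]2O[C@@]3([C@H]1C#C[Si](C(C)C)(C(C)C)C(C)C)C=CC(=O)C[C@H]3C=C2c1ccc(OC)c(OCOC)c1OC
F7 | step 18 | trimethylsilyl dienol ether of F6 (C18–OSiMe3, C18=C20) | COc1cc(OCOC)ccc1C[C@@H]1[C@@H]2O[C@@]3([C@H]1C#C[Si](C(C)C)(C(C)C)C(C)C)C=CC(O[Si](C)(C)C)=C[C@H]3C=C2c1ccc(OC)c(OCOC)c1OC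
F8 | step 15 | [2,4-dimethoxy-3-(methoxymethoxy)phenyl]boronic acid | COCOc1c(OC)ccc(B(O)O)c1OC
F9 | step 15 | (1Z,3S,4S,5S)-2-[2,4-dimethoxy-3-(methoxymethoxy)phenyl]-4-[2-methoxy-4-(methoxymethoxy)benzyl]-5-{4-[(triisopropylsilyl)oxy]phenyl}-7-(triisopropylsilyl)-1-(trimethylsilyl)hept-1-en-6-yn-3-ol | C[Si](C)(C)/C=C(\[C@@H](O)[C@@H](Cc1ccc(OCOC)cc1OC)[C@H](C#C[Si](C(C)C)(C(C)C)C(C)C)c1ccc(O[Si](C(C)C)(C(C)C)C(C)C)cc1)c1ccc(OC)c(OCOC)c1OC
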